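## Retrosynthetic overview

- Epinortrachelogenin is (3R,4S), with 3-OH trans to the 4-benzyl group and the two benzyl groups cis ⇐ last-step oxygenation of a matairesinol-type lactone enolate anti to the 4-benzyl group, the counterpart of the late 8-hydroxylation in the biosynthesis.
- Lactone ⇐ aerobic dehydrogenation of a C2-symmetric secoisolariciresinol-type 1,4-diol through the lactol, as the dehydrogenase does; the two CH2OH groups need no differentiation.
- Diol ⇐ C8–C8′ bond by auxiliary-directed oxidative homodimerization of two molecules of a dihydroferulic acid enolate, the counterpart of the oxidative 8–8′ coupling of two C6C3 units; one bond sets both backbone stereocentres.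
- Monomer ⇐ dihydroferulic acid, TIPSCl and (S)-4-isopropyloxazolidin-2-one.
- Ring order: both arene rings are bought; the γ-lactone is the only ring made (step 5). The C3 centre from the dimerization is only a relay and is rebuilt in step 6.

Assumption: operations run in one flask with a single work-up count as one step, and in the dimerization (step 3) the second molecule of 6 is entered under the reagents that add atoms.

## Route

Step 1
Reactants: 1 3-(4-hydroxy-3-methoxyphenyl)propanoic acid (dihydroferulic acid)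
Product: 3 3-[3-methoxy-4-(triisopropylsilyloxy)phenyl]propanoic acid, via silyl ester 2 (not isolated)
Conditions: TIPSCl (2.2 equiv), imidazole, DMF, rt; then K2CO3, MeOH/THF/H2O, rt; 1 M HCl
Reagents that add atoms: triisopropylsilyl chloride, CC(C)[Si](Cl)(C(C)C)C(C)C
Why: Silyl protection of phenol and acid followed by selective solvolysis of the much more labile silyl ester leaves the phenol as a base-stable aryl TIPS ether (protecting-group chemistry, no stereocentre).

Step 2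
Reactants: 3 3-[3-methoxy-4-(triisopropylsilyloxy)phenyl]propanoic acid; 4 (S)-4-isopropyloxazolidin-2-one
Product: 6 (S)-4-isopropyl-3-{3-[3-methoxy-4-(triisopropylsilyloxy)phenyl]propanoyl}oxazolidin-2-one, via mixed pivalic anhydride 5 (not isolated)
Conditions: PivCl, Et3N, THF, −20 °C; then LiCl, −20 °C to rt
Reagents that add atoms: none
Why: N-Acylation of the Evans auxiliary through the mixed pivalic anhydride with LiCl activation occurs at the unhindered acyl carbon and leaves the (S) centre of 4 untouched.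

Step 3
Reactants: 6 (S)-4-isopropyl-3-{3-[3-methoxy-4-(triisopropylsilyloxy)phenyl]propanoyl}oxazolidin-2-one (2 equiv; two molecules are joined)
Product: 8 (2R,3R)-2,3-bis[3-methoxy-4-(triisopropylsilyloxy)benzyl]-1,4-bis[(S)-4-isopropyl-2-oxooxazolidin-3-yl]butane-1,4-dione, via lithium Z-enolate 7 (not isolated)
Conditions: LiN(iPr)2 (1.1 equiv), THF, −78 °C; then TiCl4 (1.1 equiv), −78 °C to rt
Reagents that add atoms: second molecule of compound 6 (the homocoupling partner), COc1cc(CCC(=O)N2[C@@H](C(C)C)COC2=O)ccc1O[Si](C(C)C)(C(C)C)C(C)C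
Why: Oxidative enolate homocoupling, the laboratory counterpart of the oxidative 8–8′ coupling of two C6C3 units: each molecule of 6 gives the chelated Z-enolate, TiCl4 oxidizes it by one electron (titanium goes from tetravalent to trivalent) and the two α-carbonyl radicals join on the faces anti to the isopropyl groups, so both new centres are R (minor 2R,3S isomer removed by chromatography).

Step 4
Reactants: 8 (2R,3R)-2,3-bis[3-methoxy-4-(triisopropylsilyloxy)benzyl]-1,4-bis[(S)-4-isopropyl-2-oxooxazolidin-3-yl]butane-1,4-dione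
Product: 9 (2R,3R)-2,3-bis[3-methoxy-4-(triisopropylsilyloxy)benzyl]butane-1,4-diol
Conditions: LiBH4, THF, 0 °C to rt; H2O
Reagents that add atoms: none
Why: Reductive cleavage of both N-acyloxazolidinones by hydride attack at the exocyclic carbonyls gives the C2-symmetric secoisolariciresinol-type diol without touching either stereocentre and returns the auxiliary.

Step 5
Reactants: 9 (2R,3R)-2,3-bis[3-methoxy-4-(triisopropylsilyloxy)benzyl]butane-1,4-diol
Product: 11 (3R,4R)-3,4-bis[3-methoxy-4-(triisopropylsilyloxy)benzyl]dihydrofuran-2(3H)-one, via lactol 10 (not isolated)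
Conditions: [Cu(MeCN)4]OTf (5 mol %), 4,4′-dimethoxy-2,2′-bipyridine (5 mol %), 9-azabicyclo[3.3.1]nonane N-oxyl (ABNO, 1 mol %), N-methylimidazole (10 mol %), MeCN, air, rt
Reagents that add atoms: none
Why: Aerobic alcohol oxidation with the [Cu(MeCN)4]OTf/ABNO catalyst pair (Stahl oxidative lactonization) takes one CH2OH to the aldehyde, which closes to the lactol and is dehydrogenated again, the same diol → lactol → lactone path by which secoisolariciresinol dehydrogenase makes matairesinol, and because 9 is C2-symmetric either hydroxyl gives the same lactone while C4 cannot epimerize.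

Step 6
Reactants: 11 (3R,4R)-3,4-bis[3-methoxy-4-(triisopropylsilyloxy)benzyl]dihydrofuran-2(3H)-one
Product: 14 epinortrachelogenin, via potassium enolate 12 (not isolated), via bis-TIPS ether 13 (not isolated)
Conditions: KN(SiMe3)2, THF, −78 °C; 2-(phenylsulfonyl)-3-phenyloxaziridine, −78 °C; AcOH; then Bu4NF, 0 °C
Reagents that add atoms: 2-(phenylsulfonyl)-3-phenyloxaziridine, O=S(=O)(c1ccccc1)N1OC1c1ccccc1
Why: Davis enolate oxidation: the enolate is planar at C3, so the oxaziridine delivers oxygen to the face anti to the 4-benzyl group, placing 3-OH trans and the 3-benzyl group cis to it (3R), after which fluoride cleaves both aryl silyl ethers in the same flask.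

## Compound list

1 | 3-(4-hydroxy-3-methoxyphenyl)propanoic acid (dihydroferulic acid) | COc1cc(CCC(=O)O)ccc1O | starting material
2 | triisopropylsilyl 3-[3-methoxy-4-(triisopropylsilyloxy)phenyl]propanoate | COc1cc(CCC(=O)O[Si](C(C)C)(C(C)C)C(C)C)ccc1O[Si](C(C)C)(C(C)C)C(C)C | intermediate
3 | 3-[3-methoxy-4-(triisopropylsilyloxy)phenyl]propanoic acid | COc1cc(CCC(=O)O)ccc1O[Si](C(C)C)(C(C)C)C(C)C | intermediate
4 | (S)-4-isopropyloxazolidin-2-one | CC(C)[C@H]1COC(=O)N1 | starting material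
5 | 3-[3-methoxy-4-(triisopropylsilyloxy)phenyl]propanoic pivalic anhydride | COc1cc(CCC(=O)OC(=O)C(C)(C)C)ccc1O[Si](C(C)C)(C(C)C)C(C)C | intermediate
6 | (S)-4-isopropyl-3-{3-[3-methoxy-4-(triisopropylsilyloxy)phenyl]propanoyl}oxazolidin-2-one | COc1cc(CCC(=O)N2[C@@H](C(C)C)COC2=O)ccc1O[Si](C(C)C)(C(C)C)C(C)C | intermediate
7 | lithium (Z)-enolate of 6 | [Li+].[O-]/C(=C\Cc1ccc(O[Si](C(C)C)(C(C)C)C(C)C)c(OC)c1)N1[C@@H](C(C)C)COC1=O | intermediate
8 | (2R,3R)-2,3-bis[3-methoxy-4-(triisopropylsilyloxy)benzyl]-1,4-bis[(S)-4-isopropyl-2-oxooxazolidin-3-yl]butane-1,4-dione | O=C(N1[C@@H](C(C)C)COC1=O)[C@H](Cc1ccc(O[Si](C(C)C)(C(C)C)C(C)C)c(OC)c1)[C@@H](Cc1ccc(O[Si](C(C)C)(C(C)C)C(C)C)c(OC)c1)C(=O)N1[C@@H](C(C)C)COC1=O | intermediate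
9 | (2R,3R)-2,3-bis[3-methoxy-4-(triisopropylsilyloxy)benzyl]butane-1,4-diol | OC[C@H](Cc1ccc(O[Si](C(C)C)(C(C)C)C(C)C)c(OC)c1)[C@H](CO)Cc1ccc(O[Si](C(C)C)(C(C)C)C(C)C)c(OC)c1 | intermediate
10 | (3R,4R)-3,4-bis[3-methoxy-4-(triisopropylsilyloxy)benzyl]tetrahydrofuran-2-ol (both anomers) | COc1cc(C[C@H]2COC(O)[C@@H]2Cc2ccc(O[Si](C(C)C)(C(C)C)C(C)C)c(OC)c2)ccc1O[Si](C(C)C)(C(C)C)C(C)C | intermediate
11 | (3R,4R)-3,4-bis[3-methoxy-4-(triisopropylsilyloxy)benzyl]dihydrofuran-2(3H)-one | COc1cc(C[C@H]2COC(=O)[C@@H]2Cc2ccc(O[Si](C(C)C)(C(C)C)C(C)C)c(OC)c2)ccc1O[Si](C(C)C)(C(C)C)C(C)C | intermediate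
12 | potassium enolate of 11 (C3 planar, 4R) | [K+].COc1cc(C[C@H]2COC([O-])=C2Cc2ccc(O[Si](C(C)C)(C(C)C)C(C)C)c(OC)c2)ccc1O[Si](C(C)C)(C(C)C)C(C)C | intermediate
13 | (3R,4S)-3-hydroxy-3,4-bis[3-methoxy-4-(triisopropylsilyloxy)benzyl]dihydrofuran-2(3H)-one | COc1cc(C[C@H]2COC(=O)[C@@]2(O)Cc2ccc(O[Si](C(C)C)(C(C)C)C(C)C)c(OC)c2)ccc1O[Si](C(C)C)(C(C)C)C(C)C | intermediate
14 | epinortrachelogenin, (3R,4S)-3-hydroxy-3,4-bis(4-hydroxy-3-methoxybenzyl)dihydrofuran-2(3H)-one | COc1cc(C[C@H]2COC(=O)[C@@]2(O)Cc2ccc(O)c(OC)c2)ccc1O | target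

## Step count and risks

Total step count: 6. Longest linear sequence: 6 (1 → 3 → 6 → 8 → 9 → 11 → 14); the auxiliary 4 is bought.

Steps most likely to fail: step 3, step 5 and step 6.

Step 3 (yield and R,R/R,S ratio of the radical dimerization, and tolerance of the aryl silyl ethers toward TiCl4). The fallback makes the C8–C8′ bond ionically; it sets out from 6 and comes back at 11. Evans alkylation of 6 (NaN(SiMe3)2, THF, −78 °C; tert-butyl bromoacetate) gives tert-butyl (3R)-4-[(S)-4-isopropyl-2-oxooxazolidin-3-yl]-3-[3-methoxy-4-(triisopropylsilyloxy)benzyl]-4-oxobutanoate F1. LiBH4 cleaves the auxiliary to give tert-butyl (3R)-4-hydroxy-3-[3-methoxy-4-(triisopropylsilyloxy)benzyl]butanoate F2. Catalytic p-toluenesulfonic acid in warm toluene closes it to (R)-4-[3-methoxy-4-(triisopropylsilyloxy)benzyl]dihydrofuran-2(3H)-one F3. Its lithium enolate (LiN(iPr)2, −78 °C) adds, anti to the 4-benzyl group, to 3-methoxy-4-(triisopropylsilyloxy)benzaldehyde F4 (from vanillin, TIPSCl and imidazole). This gives the trans aldol adduct (3S,4R)-3-{hydroxy[3-methoxy-4-(triisopropylsilyloxy)phenyl]methyl}-4-[3-methoxy-4-(triisopropylsilyloxy)benzyl]dihydrofuran-2(3H)-one F5 as a carbinol mixture. Hydrogenolysis of the benzylic hydroxyl (H2, Pd/C, palladium on carbon, EtOAc/AcOH) gives 11.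

Step 5 (aerobic lactonization stalling at the lactol or over-oxidizing the electron-rich substrate). The fallback closes the ring at the diacid oxidation level; it sets out from 8 and comes back at 11. LiOH/H2O2 (THF/H2O, 0 °C) converts 8 into (2R,3R)-2,3-bis[3-methoxy-4-(triisopropylsilyloxy)benzyl]succinic acid F6. Acetic anhydride at reflux gives the trans anhydride (3R,4R)-3,4-bis[3-methoxy-4-(triisopropylsilyloxy)benzyl]dihydrofuran-2,5-dione F7. NaBH4 in THF reduces one of its two equivalent carbonyl groups to give 11.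

Step 6 (facial selectivity of oxygen transfer, or addition of the enolate to the sulfonimine by-product). The fallback installs the tertiary alcohol by dihydroxylation; it sets out from 11 and comes back at 13. Bromination of the potassium enolate (KN(SiMe3)2; CBr4, −78 °C) gives (3R,4S)-3-bromo-3,4-bis[3-methoxy-4-(triisopropylsilyloxy)benzyl]dihydrofuran-2(3H)-one F8, with bromine trans to the 4-benzyl group and therefore syn to H-4. Anti elimination with 1,8-diazabicyclo[5.4.0]undec-7-ene can then only go toward the benzylic hydrogens, giving (R,E)-3-[3-methoxy-4-(triisopropylsilyloxy)benzylidene]-4-[3-methoxy-4-(triisopropylsilyloxy)benzyl]dihydrofuran-2(3H)-one F9. OsO4 (catalytic) with N-methylmorpholine N-oxide adds anti to the 4-benzyl group to give (3S,4S)-3-hydroxy-3-{(R)-hydroxy[3-methoxy-4-(triisopropylsilyloxy)phenyl]methyl}-4-[3-methoxy-4-(triisopropylsilyloxy)benzyl]dihydrofuran-2(3H)-one F10. Hydrogenolysis of the benzylic hydroxyl (H2, Pd/C, EtOAc/AcOH) gives 13, which is desilylated with Bu4NF/AcOH as in step 6.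

## Further compounds

F1 | step 3 | tert-butyl (3R)-4-[(S)-4-isopropyl-2-oxooxazolidin-3-yl]-3-[3-methoxy-4-(triisopropylsilyloxy)benzyl]-4-oxobutanoate | CC(C)(C)OC(=O)C[C@@H](Cc1ccc(O[Si](C(C)C)(C(C)C)C(C)C)c(OC)c1)C(=O)N1[C@@H](C(C)C)COC1=O
F2 | step 3 | tert-butyl (3R)-4-hydroxy-3-[3-methoxy-4-(triisopropylsilyloxy)benzyl]butanoate | CC(C)(C)OC(=O)C[C@@H](Cc1ccc(O[Si](C(C)C)(C(C)C)C(C)C)c(OC)c1)CO
F3 | step 3 | (R)-4-[3-methoxy-4-(triisopropylsilyloxy)benzyl]dihydrofuran-2(3H)-one | O=C1C[C@@H](Cc2ccc(O[Si](C(C)C)(C(C)C)C(C)C)c(OC)c2)CO1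
F4 | step 3 | 3-methoxy-4-(triisopropylsilyloxy)benzaldehyde | COc1cc(C=O)ccc1O[Si](C(C)C)(C(C)C)C(C)C
F5 | step 3 | (3S,4R)-3-{hydroxy[3-methoxy-4-(triisopropylsilyloxy)phenyl]methyl}-4-[3-methoxy-4-(triisopropylsilyloxy)benzyl]dihydrofuran-2(3H)-one (carbinol mixture) | COc1cc(C[C@H]2COC(=O)[C@@H]2C(O)c2ccc(O[Si](C(C)C)(C(C)C)C(C)C)c(OC)c2)ccc1O[Si](C(C)C)(C(C)C)C(C)C
F6 | step 5 | (2R,3R)-2,3-bis[3-methoxy-4-(triisopropylsilyloxy)benzyl]succinic acid | OC(=O)[C@H](Cc1ccc(O[Si](C(C)C)(C(C)C)C(C)C)c(OC)c1)[C@@H](Cc1ccc(O[Si](C(C)C)(C(C)C)C(C)C)c(OC)c1)C(=O)O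
F7 | step 5 | (3R,4R)-3,4-bis[3-methoxy-4-(triisopropylsilyloxy)benzyl]dihydrofuran-2,5-dione | O=C1OC(=O)[C@H](Cc2ccc(O[Si](C(C)C)(C(C)C)C(C)C)c(OC)c2)[C@H]1Cc1ccc(O[Si](C(C)C)(C(C)C)C(C)C)c(OC)c1
F8 | step 6 | (3R,4S)-3-bromo-3,4-bis[3-methoxy-4-(triisopropylsilyloxy)benzyl]dihydrofuran-2(3H)-one | COc1cc(C[C@H]2COC(=O)[C@@]2(Br)Cc2ccc(O[Si](C(C)C)(C(C)C)C(C)C)c(OC)c2)ccc1O[Si](C(C)C)(C(C)C)C(C)C
F9 | step 6 | (R,E)-3-[3-methoxy-4-(triisopropylsilyloxy)benzylidene]-4-[3-methoxy-4-(triisopropylsilyloxy)benzyl]dihydrofuran-2(3H)-one | COc1cc(C[C@H]2COC(=O)/C2=C/c2ccc(O[Si](C(C)C)(C(C)C)C(C)C)c(OC)c2)ccc1O[Si](C(C)C)(C(C)C)C(C)C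
F10 | step 6 | (3S,4S)-3-hydroxy-3-{(R)-hydroxy[3-methoxy-4-(triisopropylsilyloxy)phenyl]methyl}-4-[3-methoxy-4-(triisopropylsilyloxy)benzyl]dihydrofuran-2(3H)-one | COc1cc(C[C@H]2COC(=O)[C@@]2(O)[C@H](O)c2ccc(O[Si](C(C)C)(C(C)C)C(C)C)c(OC)c2)ccc1O[Si](C(C)C)(C(C)C)C(C)C
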